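## Retrosynthetic overview

1. Target 17 is the ring-chain (hemiketal) tautomer of (2R)-flavanone 16. The bond from the ring B oxygen O2' to C4 is cut first; it can only re-form as the cis-bridged 2,8-dioxabicyclo[3.3.1]nonane, so only C2 has to be controlled.
2. The chroman-4-one ring (O1, C2, C3, C4, C4a, C8a) is not closed by cyclisation. It is traced to the five-membered dihydrofuran ring (O1, C2, C4, C4a, C8a) of cyclopropanol 14, in which a CH2 bridges C2 and C4; breaking the C2–C4 bond inserts that CH2 as C3 (strain-release ring expansion, five to six).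
3. Enabling feature: in ring C the unsubstituted C3H2 lies between C2, which bears O1 and aryl ring B and can take the electron pair and a proton, and C4, whose oxygen becomes the carbonyl. This O1–C2(aryl)–CH2–C4(=O) array is a ring-opened 1-hydroxy-2-aryl-2-aryloxycyclopropane.
4. 14 comes from iodomethyl ketone 13 (3-exo closure of C3–C4), and 13 from hydroxy ester 10 in three functional-group steps. 10 is assembled from ring A aldehyde 3 and ring B diazo ester 9 by carbene O–H insertion/aldol, which closes the furan ring and sets the quaternary C2.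
5. Ring order: dimethylpyran (step 2), dihydrofuran (step 6), cyclopropane (step 10), then the chromanone ring by expansion together with the hemiketal ring (step 11).

Key step: step 11

Remark: 1 and 4 are taken as commercial. Flavanone numbering (O1, C2, C3, C4, C4a, C5–C8, C8a; ring B atoms primed) is used for corresponding atoms of all intermediates; the ring-fusion carbons of the cyclopropane in 14 and 15 are also called C1a (= C2) and C6b (= C4).

## Route

Step 1
Reactants: 1 2,4-dihydroxy-6-methoxybenzaldehyde
Product: 2 2,4-dihydroxy-6-methoxy-3-(3-methylbut-2-en-1-yl)benzaldehyde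
Conditions: prenyl bromide (1.1 equiv), KOH (10% aq), 0 °C → rt
Reagents that add atoms: prenyl bromide (1-bromo-3-methylbut-2-ene), CC(C)=CCBr
Why: C-prenylation of an acylphloroglucinol phenoxide in water, in which the ring carbon between the two free hydroxyls is the most nucleophilic position; O-prenyl ethers and the minor regioisomer are separated.

Step 2
Reactants: 2 2,4-dihydroxy-6-methoxy-3-(3-methylbut-2-en-1-yl)benzaldehyde
Product: 3 7-hydroxy-5-methoxy-2,2-dimethyl-8-(3-methylbut-2-en-1-yl)-2H-chromene-6-carbaldehyde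
Conditions: 3-methylbut-2-enal (2 equiv), ethylenediammonium diacetate (10 mol %), toluene, reflux
Reagents that add atoms: 3-methylbut-2-enal, CC(C)=CC=O
Why: Amine-catalysed condensation of the enal at the only free ring carbon followed by oxa-6π electrocyclisation onto the 4-oxygen (formal [3+3] chromene annulation) should give a single linear pyran, because the other ortho carbon is blocked by prenyl and the methoxy oxygen cannot close.

Step 3
Reactants: 4 2-bromobenzene-1,3-diol
Product: 5 2-bromo-1,3-bis(tert-butyldimethylsilyloxy)benzene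
Conditions: TBSCl (2.3 equiv), imidazole (5 equiv), DMF, rt
Reagents that add atoms: tert-butyldimethylsilyl chloride, CC(C)(C)[Si](C)(C)Cl
Why: Standard silylation of phenols; silyl ethers are chosen because they offer no C–H bond next to oxygen for carbene insertion in step 6 and fall off under the fluoride of step 11.

Step 4
Reactants: 5 2-bromo-1,3-bis(tert-butyldimethylsilyloxy)benzene
Product: 7 methyl 2-[2,6-bis(tert-butyldimethylsilyloxy)phenyl]-2-oxoacetate, via aryllithium 6 (not isolated)
Conditions: n-BuLi (1.05 equiv), Et2O, −78 °C, 15 min; cannulated into dimethyl oxalate (3 equiv), Et2O, −78 °C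
Reagents that add atoms: dimethyl oxalate, COC(=O)C(=O)OC
Why: Bromine–lithium exchange and acyl substitution on excess oxalate diester (inverse addition stops at the keto ester); at −78 °C in ether the 1,3 O→C silyl shift of the ortho-lithiated silyl ether should be slower than trapping.

Step 5
Reactants: 7 methyl 2-[2,6-bis(tert-butyldimethylsilyloxy)phenyl]-2-oxoacetate
Product: 9 methyl 2-[2,6-bis(tert-butyldimethylsilyloxy)phenyl]-2-diazoacetate, via tosylhydrazone 8 (not isolated)
Conditions: TsNHNH2 (1.1 equiv), toluene, 70 °C; then DBU (1.5 equiv), CH2Cl2, 0 °C → rt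
Reagents that add atoms: p-toluenesulfonyl hydrazide, Cc1ccc(cc1)S(=O)(=O)NN
Why: Bamford–Stevens route to aryl diazoacetates: condensation to the tosylhydrazone of the aryl glyoxylate, then base-induced loss of sulfinate.

Step 6
Reactants: 3 7-hydroxy-5-methoxy-2,2-dimethyl-8-(3-methylbut-2-en-1-yl)-2H-chromene-6-carbaldehyde; 9 methyl 2-[2,6-bis(tert-butyldimethylsilyloxy)phenyl]-2-diazoacetate
Product: 10 methyl (2S,3R)-2-[2,6-bis(tert-butyldimethylsilyloxy)phenyl]-3-hydroxy-4-methoxy-7,7-dimethyl-9-(3-methylbut-2-en-1-yl)-2,3-dihydro-7H-furo[3,2-g]chromene-2-carboxylate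
Conditions: Rh2(OAc)4 (2 mol %), (R)-TRIP (10 mol %), 4 Å MS, CH2Cl2, 0 °C, 9 (1.5 equiv) added over 2 h
Reagents that add atoms: none
Why: The Rh2(OAc)4 carbene from 9 inserts into the phenolic O–H of 3 and the oxonium ylide (enol) is caught by the neighbouring aldehyde, activated by the chiral phosphoric acid, in an intramolecular aldol (5-exo-trig) before it is protonated (carbene O–H insertion with aldol-type ylide trapping under Rh2(OAc)4/chiral phosphoric acid cooperative catalysis), so the acid should set the quaternary centre as 2S (its enantiomer is chosen accordingly), while the carbinol centre (expected cis to the ester) is erased in step 8.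

Step 7
Reactants: 10 hydroxy ester
Product: 11 (2R,3R)-2-[2,6-bis(tert-butyldimethylsilyloxy)phenyl]-2-(hydroxymethyl)-4-methoxy-7,7-dimethyl-9-(3-methylbut-2-en-1-yl)-2,3-dihydro-7H-furo[3,2-g]chromen-3-ol
Conditions: i-Bu2AlH (5 equiv), CH2Cl2, −78 → −30 °C; Rochelle salt
Reagents that add atoms: none
Why: Hydride reduction of the ester to the primary alcohol; at low temperature the covalent aluminium alkoxide of the carbinol should not undergo retro-aldol, so the quaternary centre is untouched (the descriptor changes only by priority).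

Step 8
Reactants: 11 diol
Product: 12 (2R)-2-[2,6-bis(tert-butyldimethylsilyloxy)phenyl]-2-(hydroxymethyl)-4-methoxy-7,7-dimethyl-9-(3-methylbut-2-en-1-yl)-7H-furo[3,2-g]chromen-3(2H)-one
Conditions: MnO2 (activated, 20 equiv), CH2Cl2, rt
Reagents that add atoms: none
Why: MnO2 oxidises the benzylic secondary alcohol chemoselectively over the neopentyl primary alcohol, and the neutral conditions avoid retro-aldol loss of formaldehyde from the β-hydroxy ketone.

Step 9
Reactants: 12 hydroxy ketone
Product: 13 (2S)-2-[2,6-bis(tert-butyldimethylsilyloxy)phenyl]-2-(iodomethyl)-4-methoxy-7,7-dimethyl-9-(3-methylbut-2-en-1-yl)-7H-furo[3,2-g]chromen-3(2H)-one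
Conditions: PPh3 (1.5 equiv), I2 (1.5 equiv), imidazole (3 equiv), toluene, 60 °C
Reagents that add atoms: iodine, II
Why: Appel-type (Garegg–Samuelsson) iodination through the alkoxyphosphonium salt, which converts neopentyl-type alcohols without skeletal rearrangement; the quaternary centre is not involved (descriptor changes by priority only).

Step 10
Reactants: 13 iodomethyl ketone
Product: 14 cyclopropanol (1aS,6bS): the skeleton of 13 with the CH2 bonded to both C2 and the former carbonyl carbon (2-oxabicyclo[3.1.0]hexane unit); C1a bears the ring oxygen and the 2,6-bis(tert-butyldimethylsilyloxy)phenyl group and C6b the OH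
Conditions: SmI2 (2.5 equiv), THF, −78 °C, 30 min; sat. NH4Cl
Reagents that add atoms: none
Why: Electron transfer from SmI2 gives a ketyl (or, after C–I reduction, an alkylsamarium) that closes the C3–C4 bond in a Barbier-type 3-exo cyclisation, the reaction type used to make cyclopropanols from β-halo ketones; the ring fusion can only be cis, so C6b follows from the C1a centre, and the cold neutral quench should keep the alkoxide from opening.

Step 11
Reactants: 14 cyclopropanol
Product: 17 target hemiketal CNP0170313.2, via bis-phenol cyclopropanol 15 (not isolated), via ring-opened flavanone 16 (not isolated)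
Conditions: TBAF·3H2O (3 equiv), THF, −20 → 0 °C; then AcOH (4 equiv), pH 7 phosphate buffer
Reagents that add atoms: none
Why: Proposed new method: fluoride removes both aryl silyl groups to give the bis-phenoxide of 15, whose 2'-phenoxide lies next to the cyclopropanol OH and serves as base; the C6b alkoxide pushes into the C6b–C1a bond (shared by the cyclopropane and the dihydrofuran ring), which breaks toward C1a because that carbon is benzylic and bears O1, while water or HF protonates C1a from the side opposite to C6b (SE2, inversion), so the five-membered ring becomes the chroman-4-one ring of 16 with the former cyclopropane CH2 as C3. The closest known reaction types are the base-induced opening of 2-arylcyclopropanols to β-aryl ketones, which cleaves toward the benzylic carbon with inversion there, and the one-carbon Dowd–Beckwith ring expansion of 2-(halomethyl)cycloalkanones through bicyclic cyclopropyloxy intermediates; new is the use on a cyclopropa[b]benzofuran-6b-ol to carry chirality from a quaternary carbon to the C2–H centre. The chromanone ring is not closed by bond formation but arises by cleavage of the zero-atom bridge of the 2-oxabicyclo[3.1.0]hexane unit (five to six), and on neutralisation the 2'-OH adds to the C4 carbonyl of 16 (6-exo-trig hemiketalisation) to close the second six-membered ring of the 2,8-dioxabicyclo[3.3.1]nonane. C2 (R) should come from the 1aS centre of 14 by inversion, and C4 (R) is fixed by C2 because the one-carbon bridge allows only the cis-bridged hemiketal. The step needs internal (C6b–C1a) instead of external (C6b–CH2) cleavage, secured by aryl ring B and O1 on C1a, and it needs 16 not to be reopened by base (retro-oxa-Michael or quinone methide), which the low temperature, the hydrated fluoride and the immediate acidification are meant to secure.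

## Compound list

1 | 2,4-dihydroxy-6-methoxybenzaldehyde | COc1cc(O)cc(O)c1C=O | starting material
2 | 2,4-dihydroxy-6-methoxy-3-(3-methylbut-2-en-1-yl)benzaldehyde | COc1cc(O)c(CC=C(C)C)c(O)c1C=O | intermediate
3 | 7-hydroxy-5-methoxy-2,2-dimethyl-8-(3-methylbut-2-en-1-yl)-2H-chromene-6-carbaldehyde | COc1c(C=O)c(O)c(CC=C(C)C)c2OC(C)(C)C=Cc12 | intermediate
4 | 2-bromobenzene-1,3-diol (2-bromoresorcinol) | Oc1cccc(O)c1Br | starting material
5 | 2-bromo-1,3-bis(tert-butyldimethylsilyloxy)benzene | CC(C)(C)[Si](C)(C)Oc1cccc(O[Si](C)(C)C(C)(C)C)c1Br | intermediate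
6 | [2,6-bis(tert-butyldimethylsilyloxy)phenyl]lithium | [Li]c1c(O[Si](C)(C)C(C)(C)C)cccc1O[Si](C)(C)C(C)(C)C | intermediate
7 | methyl 2-[2,6-bis(tert-butyldimethylsilyloxy)phenyl]-2-oxoacetate | COC(=O)C(=O)c1c(O[Si](C)(C)C(C)(C)C)cccc1O[Si](C)(C)C(C)(C)C | intermediate
8 | methyl 2-[2,6-bis(tert-butyldimethylsilyloxy)phenyl]-2-(tosylhydrazono)acetate | COC(=O)C(=NNS(=O)(=O)c1ccc(C)cc1)c1c(O[Si](C)(C)C(C)(C)C)cccc1O[Si](C)(C)C(C)(C)C | intermediate
9 | methyl 2-[2,6-bis(tert-butyldimethylsilyloxy)phenyl]-2-diazoacetate | COC(=O)C(=[N+]=[N-])c1c(O[Si](C)(C)C(C)(C)C)cccc1O[Si](C)(C)C(C)(C)C | intermediate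
10 | methyl (2S,3R)-2-[2,6-bis(tert-butyldimethylsilyloxy)phenyl]-3-hydroxy-4-methoxy-7,7-dimethyl-9-(3-methylbut-2-en-1-yl)-2,3-dihydro-7H-furo[3,2-g]chromene-2-carboxylate | COc1c2c(c(CC=C(C)C)c3c1[C@@H](O)[C@](O3)(C(=O)OC)c4c(O[Si](C)(C)C(C)(C)C)cccc4O[Si](C)(C)C(C)(C)C)OC(C)(C)C=C2 | intermediate
11 | (2R,3R)-2-[2,6-bis(tert-butyldimethylsilyloxy)phenyl]-2-(hydroxymethyl)-4-methoxy-7,7-dimethyl-9-(3-methylbut-2-en-1-yl)-2,3-dihydro-7H-furo[3,2-g]chromen-3-ol | COc1c2c(c(CC=C(C)C)c3c1[C@@H](O)[C@](O3)(CO)c4c(O[Si](C)(C)C(C)(C)C)cccc4O[Si](C)(C)C(C)(C)C)OC(C)(C)C=C2 | intermediate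
12 | (2R)-2-[2,6-bis(tert-butyldimethylsilyloxy)phenyl]-2-(hydroxymethyl)-4-methoxy-7,7-dimethyl-9-(3-methylbut-2-en-1-yl)-7H-furo[3,2-g]chromen-3(2H)-one | COc1c2c(c(CC=C(C)C)c3c1C(=O)[C@](O3)(CO)c4c(O[Si](C)(C)C(C)(C)C)cccc4O[Si](C)(C)C(C)(C)C)OC(C)(C)C=C2 | intermediate
13 | (2S)-2-[2,6-bis(tert-butyldimethylsilyloxy)phenyl]-2-(iodomethyl)-4-methoxy-7,7-dimethyl-9-(3-methylbut-2-en-1-yl)-7H-furo[3,2-g]chromen-3(2H)-one | COc1c2c(c(CC=C(C)C)c3c1C(=O)[C@](O3)(CI)c4c(O[Si](C)(C)C(C)(C)C)cccc4O[Si](C)(C)C(C)(C)C)OC(C)(C)C=C2 | intermediate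
14 | cyclopropanol (1aS,6bS): CH2 bridging C2 and C3 of the furan ring of the furo[3,2-g]chromene; C1a bears the ring oxygen and the 2,6-bis(tert-butyldimethylsilyloxy)phenyl group, C6b the OH; 4-methoxy, 7,7-dimethyl and 9-prenyl as in 13 | COc1c2c(c(CC=C(C)C)c3c1[C@@]4(O)C[C@]4(O3)c5c(O[Si](C)(C)C(C)(C)C)cccc5O[Si](C)(C)C(C)(C)C)OC(C)(C)C=C2 | intermediate
15 | bis-phenol cyclopropanol (1aS,6bS): 14 with both silyl groups removed (2,6-dihydroxyphenyl on C1a) | COc1c2c(c(CC=C(C)C)c3c1[C@@]4(O)C[C@]4(O3)c5c(O)cccc5O)OC(C)(C)C=C2 | intermediate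
16 | (2R)-2-(2,6-dihydroxyphenyl)-5-methoxy-8,8-dimethyl-10-(3-methylbut-2-en-1-yl)-2,3-dihydro-4H,8H-pyrano[3,2-g]chromen-4-one | COc1c2c(c(CC=C(C)C)c3c1C(=O)C[C@@H](O3)c4c(O)cccc4O)OC(C)(C)C=C2 | intermediate
17 | CNP0170313.2: (2R,4R) cyclic hemiketal of 16 in which the 2'-oxygen of ring B is bonded to C4 (4-hydroxy-2,8-dioxabicyclo[3.3.1]nonane core, 6'-OH free) | COc1c2c(c(CC=C(C)C)c3c1[C@@]1(O)C[C@@H](O3)c3c(O)cccc3O1)OC(C)(C)C=C2 | target

## Step count and risks

Total steps: 11. Longest linear sequence: 9 (steps 3, 4, 5, 6, 7, 8, 9, 10, 11 from 4); the ring A branch is 8 steps.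

Steps most likely to fail:

1. Step 11 (proposed new method). The alkoxide may open by the external bond, or only at a temperature at which the liberated flavanone is itself reopened by base. Transfer of configuration may also be incomplete, through competing retentive protonation or reversible ring opening of 16. Fallback with known chemistry, setting out from 13: radical Dowd–Beckwith ring expansion ((Me3Si)3SiH, AIBN, benzene, 80 °C) should give racemic flavanone bis-silyl ether F1. Kinetic resolution by asymmetric transfer hydrogenation (RuCl[(S,S)-TsDPEN](p-cymene) or its antipode, whichever consumes the 2S ketone; HCO2H/Et3N) should reduce the 2S enantiomer to cis-flavan-4-ol F3 and leave (2R)-flavanone bis-silyl ether F2. Desilylation of F2 under acidic fluoride (HF·pyridine, THF, 0 °C) rejoins the route at 16, which closes to 17 on work-up.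

2. Step 6. The ylide may be protonated before the aldehyde captures it, the carbene may add to the chromene double bond, or the acid may give poor facial control at the quaternary carbon. Fallback, setting out from 3 and 9: Rh2(OAc)4 alone gives the O–H insertion product, aryl ether aldehyde F4. DBU (CH2Cl2, rt) closes it by intramolecular aldol to racemic hydroxy ester F5. Resolution of F5 by preparative chromatography on a chiral stationary phase returns to 10.

3. Step 10. The reduction may leak into the radical manifold: the primary radical attacks the carbonyl and the cyclopropyloxy radical fragments, giving racemic ring-expanded ketone. Simple deiodination is the other loss. Fallback, setting out from 13: two-electron iodine–lithium exchange (t-BuLi, 2.1 equiv, Et2O/pentane, −100 °C) with intramolecular carbonyl addition and trapping by Me3SiCl gives cyclopropanol trimethylsilyl ether F6. F6 is taken directly into the conditions of step 11, where fluoride removes all three silyl groups, and rejoins the route at 15.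

## Further compounds

F1 | step 11 | racemic 2-[2,6-bis(tert-butyldimethylsilyloxy)phenyl]-5-methoxy-8,8-dimethyl-10-(3-methylbut-2-en-1-yl)-2,3-dihydro-4H,8H-pyrano[3,2-g]chromen-4-one | COc1c2c(c(CC=C(C)C)c3c1C(=O)CC(O3)c4c(O[Si](C)(C)C(C)(C)C)cccc4O[Si](C)(C)C(C)(C)C)OC(C)(C)C=C2
F2 | step 11 | (2R)-2-[2,6-bis(tert-butyldimethylsilyloxy)phenyl]-5-methoxy-8,8-dimethyl-10-(3-methylbut-2-en-1-yl)-2,3-dihydro-4H,8H-pyrano[3,2-g]chromen-4-one | COc1c2c(c(CC=C(C)C)c3c1C(=O)C[C@@H](O3)c4c(O[Si](C)(C)C(C)(C)C)cccc4O[Si](C)(C)C(C)(C)C)OC(C)(C)C=C2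
F3 | step 11 | (2S,4S)-2-[2,6-bis(tert-butyldimethylsilyloxy)phenyl]-5-methoxy-8,8-dimethyl-10-(3-methylbut-2-en-1-yl)-3,4-dihydro-2H,8H-pyrano[3,2-g]chromen-4-ol | COc1c2c(c(CC=C(C)C)c3c1[C@@H](O)C[C@H](O3)c4c(O[Si](C)(C)C(C)(C)C)cccc4O[Si](C)(C)C(C)(C)C)OC(C)(C)C=C2
F4 | step 6 | methyl 2-[2,6-bis(tert-butyldimethylsilyloxy)phenyl]-2-{[6-formyl-5-methoxy-2,2-dimethyl-8-(3-methylbut-2-en-1-yl)-2H-chromen-7-yl]oxy}acetate | COc1c(C=O)c(OC(C(=O)OC)c3c(O[Si](C)(C)C(C)(C)C)cccc3O[Si](C)(C)C(C)(C)C)c(CC=C(C)C)c2OC(C)(C)C=Cc12
F5 | step 6 | racemic methyl 2-[2,6-bis(tert-butyldimethylsilyloxy)phenyl]-3-hydroxy-4-methoxy-7,7-dimethyl-9-(3-methylbut-2-en-1-yl)-2,3-dihydro-7H-furo[3,2-g]chromene-2-carboxylate | COc1c2c(c(CC=C(C)C)c3c1C(O)C(O3)(C(=O)OC)c4c(O[Si](C)(C)C(C)(C)C)cccc4O[Si](C)(C)C(C)(C)C)OC(C)(C)C=C2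
F6 | step 10 | trimethylsilyl ether of cyclopropanol 14 (1aS,6bS) | COc1c2c(c(CC=C(C)C)c3c1[C@@]4(O[Si](C)(C)C)C[C@]4(O3)c5c(O[Si](C)(C)C(C)(C)C)cccc5O[Si](C)(C)C(C)(C)C)OC(C)(C)C=C2
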